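Retrosynthetic overview (target numbering: C1 = oxirane carbon bearing C7H2OBz, C2 = oxirane CH, C3=C4, C5–OBz, C6–OH)
- Last disconnection: the C1–C2 oxirane lies cis to the C6 hydroxyl on the neighbouring carbon (a syn 2,3-epoxy alcohol), so it goes back to hydroxyl-directed epoxidation of cyclohexa-1,3-dienol 16.
- Key disconnection: the carbocycle is opened at C1–C6 to the acyclic (Z,Z)-iododienal 13; forward, C1 (alkenyl iodide, then alkenylchromium) adds to the C6 aldehyde. The enabling feature is that C6 is a carbinol carbon allylic to C1 once the oxirane is read as a C1=C2 alkene, and the C1=C2–C3=C4 diene, both double bonds cis inside the six-membered ring, holds C1 next to C6.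
- This addition frees exactly the one hydroxyl the target leaves unacylated; one stereocentre (C5) is relayed to C6 in the ring closure and from C6 to C1 and C2 in the epoxidation.
- 13 comes from the chiral pool: (S)-glyceraldehyde acetonide gives C4–C6, a first Wittig adds C3 and C2, and a temporary furanone ring locks the C3=C4 cis geometry and tells the C5 and C6 oxygens apart; an iodo-Wittig on the derived lactol adds C1 and C7 with the iodide in place.
- Ring order: temporary furanone (closed in step 2, opened in step 5), cyclohexadiene (step 10), oxirane (step 11).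

Key step: step 10

Assumption: (S)-2,2-dimethyl-1,3-dioxolane-4-carbaldehyde (the acetonide of L-glyceraldehyde) is taken as a purchasable chiral-pool aldehyde.

Step 1
Reactants: 1 (S)-2,2-dimethyl-1,3-dioxolane-4-carbaldehyde; 2 methyl (triphenylphosphoranylidene)acetate
Product: 3 methyl (Z)-3-[(4R)-2,2-dimethyl-1,3-dioxolan-4-yl]prop-2-enoate
Conditions: MeOH, 0 °C → rt
Reagents that add atoms: none
Why: Wittig olefination of an α-alkoxy aldehyde with a stabilised ylide in methanol is known to favour the Z-enoate, and the acetal-protected stereocentre (future C5) is not touched.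

Step 2
Reactants: 3 methyl (Z)-3-[(4R)-2,2-dimethyl-1,3-dioxolan-4-yl]prop-2-enoate
Product: 4 (5R)-5-(hydroxymethyl)furan-2(5H)-one
Conditions: H2SO4 (cat.), MeOH/H2O, rt
Reagents that add atoms: none
Why: Acid-catalysed acetal hydrolysis frees the secondary hydroxyl, which lactonises (5-exo-trig transesterification) onto the cis ester, so that only Z material closes and the primary hydroxyl (future C6) is left as the only free one.

Step 3
Reactants: 4 (5R)-5-(hydroxymethyl)furan-2(5H)-one
Product: 5 (5R)-5-{[(tert-butyldimethylsilyl)oxy]methyl}furan-2(5H)-one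
Conditions: TBSCl, imidazole, DMF, 0 °C → rt
Reagents that add atoms: tert-butyldimethylsilyl chloride, CC(C)(C)[Si](C)(C)Cl
Why: Standard imidazole-mediated silylation of a primary alcohol, mild enough not to deprotonate the γ-position of the furanone.

Step 4
Reactants: 5 (5R)-5-{[(tert-butyldimethylsilyl)oxy]methyl}furan-2(5H)-one
Product: 6 (5R)-5-{[(tert-butyldimethylsilyl)oxy]methyl}-2,5-dihydrofuran-2-ol (anomer mixture)
Conditions: i-Bu2AlH (1.1 equiv), CH2Cl2, −78 °C
Reagents that add atoms: none
Why: Partial reduction of a lactone by i-Bu2AlH stops at the aluminium hemiacetal at low temperature and should give the lactol, a masked (Z)-4-hydroxy-enal with the cis C3=C4 bond held in the ring (the anomeric centre is lost in the next step).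

Step 5
Reactants: 6 (5R)-5-{[(tert-butyldimethylsilyl)oxy]methyl}-2,5-dihydrofuran-2-ol; 7 ethyl (triphenylphosphoranylidene)acetate
Product: 9 ethyl (2Z,4Z,6R)-7-[(tert-butyldimethylsilyl)oxy]-6-hydroxy-2-iodohepta-2,4-dienoate, via ethyl iodo(triphenylphosphoranylidene)acetate 8 (not isolated)
Conditions: 7, N-iodosuccinimide, CH2Cl2, −20 °C; then 6, −20 °C → rt
Reagents that add atoms: N-iodosuccinimide, O=C1CCC(=O)N1I
Why: Wittig olefination of the open hydroxy-enal form of the lactol with the α-iodo stabilised ylide 8 should place the ester trans to the chain (iodine cis to C3, the 2Z geometry needed for ring closure), while the ring-derived 4Z bond is carried over and the lactol oxygen emerges as the free C5 hydroxyl.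

Step 6
Reactants: 9 ethyl (2Z,4Z,6R)-7-[(tert-butyldimethylsilyl)oxy]-6-hydroxy-2-iodohepta-2,4-dienoate
Product: 10 (2Z,4Z,6R)-7-[(tert-butyldimethylsilyl)oxy]-2-iodohepta-2,4-diene-1,6-diol
Conditions: i-Bu2AlH (3.5 equiv), CH2Cl2, −78 °C
Reagents that add atoms: none
Why: 1,2-Reduction of an α,β-unsaturated ester to the allylic alcohol by i-Bu2AlH leaves the alkenyl iodide, the diene geometry and the silyl ether untouched.

Step 7
Reactants: 10 (2Z,4Z,6R)-7-[(tert-butyldimethylsilyl)oxy]-2-iodohepta-2,4-diene-1,6-diol
Product: 11 (2Z,4Z,6R)-7-[(tert-butyldimethylsilyl)oxy]-2-iodohepta-2,4-diene-1,6-diyl dibenzoate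
Conditions: BzCl (2.5 equiv), pyridine, DMAP (cat.), CH2Cl2, 0 °C
Reagents that add atoms: benzoyl chloride, O=C(Cl)c1ccccc1
Why: DMAP-catalysed acylation of both free hydroxyls installs in one operation the two benzoates that the target carries at C5 and C7.

Step 8
Reactants: 11 (2Z,4Z,6R)-7-[(tert-butyldimethylsilyl)oxy]-2-iodohepta-2,4-diene-1,6-diyl dibenzoate
Product: 12 (2Z,4Z,6R)-7-hydroxy-2-iodohepta-2,4-diene-1,6-diyl dibenzoate
Conditions: HF·pyridine, THF/pyridine, 0 °C
Reagents that add atoms: none
Why: Fluoride cleavage of the primary silyl ether in a buffered acidic medium, chosen because 1,2-benzoyl shift from the secondary to the primary oxygen is slow without free alkoxide.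

Step 9
Reactants: 12 (2Z,4Z,6R)-7-hydroxy-2-iodohepta-2,4-diene-1,6-diyl dibenzoate
Product: 13 (2R,3Z,5Z)-6-iodo-1-oxohepta-3,5-diene-2,7-diyl dibenzoate
Conditions: TEMPO (cat.), PhI(OAc)2, CH2Cl2, 0 °C → rt; used at once
Reagents that add atoms: none
Why: Oxoammonium (TEMPO) oxidation of a primary alcohol runs without base, so the aldehyde should form without enolisation of the α-benzoyloxy centre (C5) or drift of the C3=C4 bond into conjugation.

Step 10
Reactants: 13 (2R,3Z,5Z)-6-iodo-1-oxohepta-3,5-diene-2,7-diyl dibenzoate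
Product: 16 [(5R,6R)-5-(benzoyloxy)-6-hydroxycyclohexa-1,3-dien-1-yl]methyl benzoate, via alkenylchromium dichloride 14 (not isolated), via chromium alkoxide 15 (not isolated)
Conditions: CrCl2 (6 equiv), NiCl2 (2 mol %), degassed DMSO/THF, 0.005 M, rt; aqueous work-up
Reagents that add atoms: none
Why: Zerovalent nickel (from NiCl2 and CrCl2) inserts into the C1–I bond with retention, transmetalation gives the alkenylchromium species 14 of trivalent chromium, and its C1 adds to the C6 aldehyde through a closed four-centre transition state to give alkoxide 15, which is protonated on work-up. The closest known reaction type is the intramolecular Nozaki–Hiyama–Kishi alkenylation of aldehydes, which tolerates esters. The cyclohexa-1,3-diene ring closes 6-exo-trig at the carbonyl carbon, helped by the (Z,Z)-diene C1=C2–C3=C4, which holds C1 within reach of C6. The new C6 centre is controlled by the C5 benzoate: the forming C1–C6 bond should lie anti to the C5–O bond (polar Felkin–Anh) while the chromium-bound carbonyl oxygen sits pseudo-equatorial, which places the hydroxyl trans to the benzoate (5R,6R). The step needs selectivity for the aldehyde over two benzoates and for ring closure over dimerisation, secured by the carbonyl selectivity and low basicity of alkenylchromium reagents and by high dilution; retention of the alkenyl geometry is inherent to the Ni/Cr couple.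

Step 11
Reactants: 16 [(5R,6R)-5-(benzoyloxy)-6-hydroxycyclohexa-1,3-dien-1-yl]methyl benzoate
Product: 17 [(1S,2S,3R,6R)-3-(benzoyloxy)-2-hydroxy-7-oxabicyclo[4.1.0]hept-4-en-1-yl]methyl benzoate (target)
Conditions: mCPBA (1.1 equiv), CH2Cl2/aq. phosphate buffer (pH 7.5), 0 °C
Reagents that add atoms: 3-chloroperoxybenzoic acid, OOC(=O)c1cccc(Cl)c1
Why: Henbest epoxidation, in which the C6 hydroxyl hydrogen-bonds the peracid and delivers oxygen to the adjacent trisubstituted C1=C2 bond on its own face (C1 and C2 set cis to C6–OH), while the C3=C4 bond is deactivated by the allylic benzoate and not directed.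

Compound list
1 | (S)-2,2-dimethyl-1,3-dioxolane-4-carbaldehyde | O=C[C@@H]1COC(C)(C)O1 | starting material
2 | methyl (triphenylphosphoranylidene)acetate | COC(=O)C=P(c1ccccc1)(c1ccccc1)c1ccccc1 | starting material
3 | methyl (Z)-3-[(4R)-2,2-dimethyl-1,3-dioxolan-4-yl]prop-2-enoate | COC(=O)/C=C\[C@@H]1COC(C)(C)O1 | intermediate
4 | (5R)-5-(hydroxymethyl)furan-2(5H)-one | O=C1C=C[C@H](CO)O1 | intermediate
5 | (5R)-5-{[(tert-butyldimethylsilyl)oxy]methyl}furan-2(5H)-one | O=C1C=C[C@H](CO[Si](C)(C)C(C)(C)C)O1 | intermediate
6 | (5R)-5-{[(tert-butyldimethylsilyl)oxy]methyl}-2,5-dihydrofuran-2-ol (anomer mixture) | OC1C=C[C@H](CO[Si](C)(C)C(C)(C)C)O1 | intermediate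
7 | ethyl (triphenylphosphoranylidene)acetate | CCOC(=O)C=P(c1ccccc1)(c1ccccc1)c1ccccc1 | starting material
8 | ethyl iodo(triphenylphosphoranylidene)acetate | CCOC(=O)C(I)=P(c1ccccc1)(c1ccccc1)c1ccccc1 | intermediate
9 | ethyl (2Z,4Z,6R)-7-[(tert-butyldimethylsilyl)oxy]-6-hydroxy-2-iodohepta-2,4-dienoate | CCOC(=O)/C(I)=C/C=C\[C@@H](O)CO[Si](C)(C)C(C)(C)C | intermediate
10 | (2Z,4Z,6R)-7-[(tert-butyldimethylsilyl)oxy]-2-iodohepta-2,4-diene-1,6-diol | OC/C(I)=C/C=C\[C@@H](O)CO[Si](C)(C)C(C)(C)C | intermediate
11 | (2Z,4Z,6R)-7-[(tert-butyldimethylsilyl)oxy]-2-iodohepta-2,4-diene-1,6-diyl dibenzoate | O=C(OC/C(I)=C/C=C\[C@@H](OC(=O)c1ccccc1)CO[Si](C)(C)C(C)(C)C)c1ccccc1 | intermediate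
12 | (2Z,4Z,6R)-7-hydroxy-2-iodohepta-2,4-diene-1,6-diyl dibenzoate | O=C(OC/C(I)=C/C=C\[C@@H](OC(=O)c1ccccc1)CO)c1ccccc1 | intermediate
13 | (2R,3Z,5Z)-6-iodo-1-oxohepta-3,5-diene-2,7-diyl dibenzoate | O=C(OC/C(I)=C/C=C\[C@@H](OC(=O)c1ccccc1)C=O)c1ccccc1 | intermediate
14 | dichloro[(2Z,4Z,6R)-1,6-bis(benzoyloxy)-7-oxohepta-2,4-dien-2-yl]chromium (trivalent chromium) | O=C(OC/C([Cr](Cl)Cl)=C/C=C\[C@@H](OC(=O)c1ccccc1)C=O)c1ccccc1 | intermediate
15 | dichlorochromium alkoxide of 16 (trivalent chromium) | O=C(OCC1=CC=C[C@@H](OC(=O)c2ccccc2)[C@@H]1O[Cr](Cl)Cl)c1ccccc1 | intermediate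
16 | [(5R,6R)-5-(benzoyloxy)-6-hydroxycyclohexa-1,3-dien-1-yl]methyl benzoate | O=C(OCC1=CC=C[C@@H](OC(=O)c2ccccc2)[C@@H]1O)c1ccccc1 | intermediate
17 | [(1S,2S,3R,6R)-3-(benzoyloxy)-2-hydroxy-7-oxabicyclo[4.1.0]hept-4-en-1-yl]methyl benzoate | O=C(OC[C@@]12O[C@@H]1C=C[C@@H](OC(=O)c1ccccc1)[C@@H]2O)c1ccccc1 | target

Total step count: 11. Longest linear sequence: 11 steps (from 1).

Steps most likely to fail

Step 10. The carbonyl addition may show poor facial selectivity (C6 epimer), and the α-benzoyloxy aldehyde may enolise before ring closure, eroding C5. The fallback moves control from the substrate to the reagent: setting out from aldehyde 13, the same C1–C6 bond is closed by the catalytic asymmetric Nozaki–Hiyama–Kishi protocol. Conditions would be CrCl2 (10 mol %) bound to a chiral sulfonamide ligand, the NiCl2 complex of 2,9-dimethyl-1,10-phenanthroline (2 mol %), Mn powder, ZrCp2Cl2 and LiCl in MeCN at rt. The ligand enantiomer is chosen to reinforce attack on the required aldehyde face, and fast turnover shortens the lifetime of the free aldehyde. The route is rejoined at dienol 16; no new compound is made.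

Step 5. The weakly nucleophilic iodo ylide may olefinate the lactol sluggishly, the freed hydroxyl may add back in conjugate fashion onto the iodo-dienoate (closure to a dihydrofuran), and the ring-derived double bond may drift from Z to E. The fallback avoids both the lactol and the free hydroxyl and sets out from enoate 3. Reduction with i-Bu2AlH (CH2Cl2, −78 °C) should give (Z)-3-[(4R)-2,2-dimethyl-1,3-dioxolan-4-yl]prop-2-en-1-ol F1. Oxidation with MnO2 (CH2Cl2, rt) should give (Z)-3-[(4R)-2,2-dimethyl-1,3-dioxolan-4-yl]prop-2-enal F2. Olefination of this free aldehyde with ylide 8 (made as in step 5) should give ethyl (2Z,4Z)-5-[(4R)-2,2-dimethyl-1,3-dioxolan-4-yl]-2-iodopenta-2,4-dienoate F3. Mild acetal hydrolysis (80% aq. AcOH, rt) should give ethyl (2Z,4Z,6R)-6,7-dihydroxy-2-iodohepta-2,4-dienoate F4. Selective silylation of the primary hydroxyl (TBSCl, imidazole, CH2Cl2, −20 °C) rejoins the route at 9.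

Step 11. The peracid may also attack the C3=C4 bond or the face anti to the hydroxyl, and the vinyl oxirane may open under the acid by-product. The fallback changes the mode of oxygen delivery from a hydrogen-bonded peracid to a metal-bound peroxide: setting out from 16, VO(acac)2 (5 mol %) and t-BuOOH in CH2Cl2 at 0 °C pass the oxygen on within a vanadate ester of the C6 alkoxide. Only the double bond allylic to C6 can then react, and only on the hydroxyl face, under non-acidic conditions. The route is rejoined at 17; no new compound is made.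

Further compounds
F1 | step 5 | (Z)-3-[(4R)-2,2-dimethyl-1,3-dioxolan-4-yl]prop-2-en-1-ol | OC/C=C\[C@@H]1COC(C)(C)O1
F2 | step 5 | (Z)-3-[(4R)-2,2-dimethyl-1,3-dioxolan-4-yl]prop-2-enal | O=C/C=C\[C@@H]1COC(C)(C)O1
F3 | step 5 | ethyl (2Z,4Z)-5-[(4R)-2,2-dimethyl-1,3-dioxolan-4-yl]-2-iodopenta-2,4-dienoate | CCOC(=O)/C(I)=C/C=C\[C@@H]1COC(C)(C)O1
F4 | step 5 | ethyl (2Z,4Z,6R)-6,7-dihydroxy-2-iodohepta-2,4-dienoate | CCOC(=O)/C(I)=C/C=C\[C@@H](O)CO
F0 | step 10 | none | none
F0 | step 11 | none | none
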